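All constants were chosen freely; the run is a simulation.

At the reading, 5.0 h after the start, target has been going on to over-reaction product at 0.095 /h for as long as it has stood. The question is the share of c(target) in c(target) plus c(over-reaction product), the selectivity for target.

common to all: second substrate 0.0500 M; free catalyst 42 µM
- amber: starting material 0.050 M; partner 0.0475 M; time 5.0 h; a closed flask charged with all of it at once and left for 5.0 h
- ochre: starting material 0.050 M; partner 0.0475 M; one stirred flow tank at steady state, fed with the mixture as stated, mean residence time 5.0 h
- green: starting material 0.050 M (fed, over 4.00 h); partner 0.0475 M; time 5.0 h; a stirred flask in which starting material is dosed at a steady rate over 4.00 h without added volume, worked up at 5.0 h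
- blue: starting material 0.050 M; partner 0.0475 M (fed, over 4.00 h); time 5.0 h; a stirred flask in which partner is dosed at a steady rate over 4.00 h without added volume, worked up at 5.0 h

1. the set-up with the highest share of target in all that became target or over-reaction product, at the outlet or at the end ("none" if the first two lie within 2 percentage points) (amber / ochre / green / blue / none)
2. share of target in all that became target or over-reaction product, at the outlet or at the end, amber
3. share of target in all that became target or over-reaction product, at the outlet or at the end, ochre
4. share of target in all that became target or over-reaction product, at the outlet or at the end, green
5. share of target in all that became target or over-reaction product, at the outlet or at the end, blue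

- the stated concentrations are those of everything mixed, before any reaction; amounts are the same in each set-up
- the feed brings no volume worth counting
- run time (amber): 5.0 h

    second substrate + free catalyst ⇌ catalyst intermediate B (K1 = 31 /M, k1 = 18000 /M/h)
    partner ⇌ dormant form (K2 = 2.5, k2 = 0.035 /h)
    partner → decomposed reagent (k3 = 0.63 /h)
    partner + catalyst intermediate B → free catalyst + second product (k4 = 920 /M/h)
    target → over-reaction product (k5 = 0.095 /h)
    starting material + free catalyst ⇌ catalyst intermediate A (K6 = 6.8 /M, k6 = 3000 /M/h)
    partner + catalyst intermediate A → free catalyst + target (k7 = 3900 /M/h)

I go to logarithms. The natural logarithm of the share, divided by 0.095 /h and with its sign turned, is a time, and I call that time the age of target. Amber and ochre look nearly the same, with one mixture and one time, so I compare them by this age.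

In amber, partner goes quickly: its half-life by decomposition alone is 1.1 h, shorter than the 7.3 h of target by its step to over-reaction product alone. Leaving the catalyst steps aside, decomposition and the turn to dormant form give partner a mean life of 1.50 h. As an estimate, I put the mean birth of target in amber that long after the start, and I take its age at the reading as the run time less the mean life of partner, 3.50 h. That gives amber a share of 71.7 %.

In ochre, the tank at steady state sends target out at c(target) divided by the residence time, and turns it over at 0.095 /h times c(target). Ochre's share is thus one over one plus 0.095 /h times 5.0 h, or 67.8 %, and its age is 4.09 h. Ochre's target is older than amber's, so ochre ends lower.

For green and blue my hand reckoning goes no further than a direction: dosing moves the birth of target later, so I expect ages below amber's.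

The forecast gives 71.5 % for amber, 67.8 % for ochre, 78 % for green and 82 % for blue, with blue best, on the ground that “Dosing partner or starting material pushes target formation later”. The simulation gives 71.2 % for amber, 67.8 % for ochre, 77.6 % for green and 81.8 % for blue, so blue is best.

Taken back through the same logarithm, amber's share means an age of 3.58 h against my 3.50 h, and blue's share means 2.11 h, less than amber's. In blue, the mean life of partner, 1.50 h, is shorter than the dosing time of 4.00 h, the feed stops 1.00 h before the reading, and target stands at an age of 2.11 h.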